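**Plan**
1. Retrosynthesis: cut the two prenyl groups (C-alkylation); open the triketone ring at the two C–C bonds that join its CH2–C(OH)=C(acyl) unit to the ring carbonyls (Claisen closure, C-acylation), which leaves hydrindane C6 as a lactone/acid pair; cut C5–C6 (6-endo radical cyclisation) and C6–C7 (reductive alkylation of Meldrum's acid); last, take C7 back into the carbocycle, turning the cyclopentane into a cyclohexane.
2. Enabling feature: in O–C1(CH3)–C7a(H)–C7 the tertiary carbinol carbon C1 is bonded to the ring carbon C7a that carries the exocyclic carbon C7. This is the product pattern of a 1,2-shift in a 2,3-epoxy-1-silyloxycyclohexane whose epoxide carbons are C7 and C7a; with C3a and its C3 side chain that six-membered ring is the p-menthane ring of limonene.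
3. Forward order: limonene oxide → allylic alcohol → syn epoxy silyl ether → ring contraction to the cyclopentane carbaldehyde → cyclohexane by oxidative radical cyclisation with a lactone bridge → triketone ring → prenyl groups → desilylation.
4. Stereochemistry: C3a and C1 come from (S)-limonene oxide; C7a from the stereospecific anti shift (epoxide face set by OH-directed epoxidation); C4 and spiro C6 from the lactone bridge in the locked trans-hydrindane chair, the lactone carbonyl later becoming the ring carbonyl next to the diprenyl carbon.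
5. Helpers removed later: the epoxide, the silyl ether (last step), the Meldrum's acid ring (lost as acetone) and the lactone bridge (opened in the Claisen step).

Key step: step 4

Remarks: hydrindane numbering is used (C1 = cyclopentane carbinol, C3a/C7a = ring fusion, C4 = cyclohexane carbinol, C6 = spiro carbon; primed numbers = triketone ring, C6' = C6, C4' = diprenyl carbon). Compound 1 is assumed to be the cis component of commercial (S)-(−)-limonene 1,2-oxide, left when the trans isomer is removed by its selective opening with an aqueous secondary amine. Tricarbonyl compounds are written as one tautomer.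

**Route**

Step 1
Reactants: 1 (1S,4S,6R)-1-methyl-4-(prop-1-en-2-yl)-7-oxabicyclo[4.1.0]heptane (epoxide oxygen trans to isopropenyl)
Product: 4 (1S,4S)-1-methyl-4-(prop-1-en-2-yl)cyclohex-2-en-1-ol (OH trans to isopropenyl), via hydroxy selenide 2 (not isolated), via selenoxide 3 (not isolated)
Conditions: (PhSe)2, NaBH4, EtOH, reflux; then THF, 30% H2O2, 0 °C → rt
Reagents that add atoms: none
Why: Epoxide-to-allylic-alcohol transposition by selenide opening and selenoxide syn-elimination: benzeneselenolate should attack the secondary epoxide carbon by SN2, and the selenoxide, having no β-hydrogen on the carbinol side, can only eliminate into the ring, so the tertiary C–O bond and its configuration are kept.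

Step 2
Reactants: 4 (1S,4S)-1-methyl-4-(prop-1-en-2-yl)cyclohex-2-en-1-ol
Product: 5 (1R,2S,5R,6R)-2-methyl-5-(prop-1-en-2-yl)-7-oxabicyclo[4.1.0]heptan-2-ol (epoxide cis to OH, trans to isopropenyl)
Conditions: VO(acac)2 (2 mol %), t-BuOOH, CH2Cl2, 0 °C → rt
Reagents that add atoms: tert-butyl hydroperoxide, CC(C)(C)OO
Why: Hydroxyl-directed vanadium-catalysed epoxidation: the vanadate ester of the allylic alcohol should deliver oxygen to the ring alkene on the hydroxyl face and leave the isolated isopropenyl group untouched.

Step 3
Reactants: 5 (1R,2S,5R,6R)-2-methyl-5-(prop-1-en-2-yl)-7-oxabicyclo[4.1.0]heptan-2-ol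
Product: 6 tert-butyldimethylsilyl ether of 5
Conditions: TBSOTf, 2,6-lutidine, CH2Cl2, −78 °C
Reagents that add atoms: tert-butyldimethylsilyl triflate, CC(C)(C)[Si](C)(C)OS(=O)(=O)C(F)(F)F
Why: Silylation of a tertiary alcohol with a silyl triflate and a hindered base; no stereocentre is touched and the epoxide should survive at low temperature.

Step 4
Reactants: 6 tert-butyldimethylsilyl ether of 5
Product: 7 (1R,2S,5S)-2-[(tert-butyldimethylsilyl)oxy]-2-methyl-5-(prop-1-en-2-yl)cyclopentane-1-carbaldehyde
Conditions: MeAl(OC6H2-2,6-tBu2-4-Br)2 (MABR, 2 equiv), CH2Cl2, −78 → −20 °C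
Reagents that add atoms: none
Why: The aluminium Lewis acid binds the epoxide oxygen, the C6–O bond (remote from the silyloxy carbon) lengthens, and the silyloxy-bearing carbon C2 shifts from C1 to C6 on the face opposite the departing oxygen while C1 becomes the formyl carbon (semipinacol 1,2-shift, Meinwald-type rearrangement). The closest known reaction types are the organoaluminium-promoted rearrangement of 2,3-epoxy silyl ethers to β-siloxy aldehydes by anti migration of the siloxy carbon, and the Lewis-acid ring contraction of cyclohexene oxides and cyclic 2,3-epoxy acylates to cyclopentanecarbaldehydes. The cyclopentane is closed by this 1,2-shift (bond C2–C6 formed, bond C2–C1 broken), so the six-membered ring loses C1 as an exocyclic carbon. The new stereocentre (the formyl-bearing carbon, later C7a) should be set by inversion at C6 and thus by the epoxide configuration from step 2; the migrating carbinol carbon keeps its configuration and the isopropenyl carbon is untouched, which gives CHO cis to OTBS and trans to isopropenyl. The step needs carbon shift instead of hydride shift and must avoid methyl migration from the carbinol carbon to C1: the electron-withdrawing C–OSi bond disfavours ionisation at C1, the aluminate oxygen on C1 is a better donor than the silyl ether oxygen, methyl migrates poorly, and this bulky Lewis acid favours carbon over hydride shift. Ionisation at C1 with shift of C5 from C6 to C1 would give the same aldehyde with the same configuration, so both ring-carbon shifts converge.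

Step 5
Reactants: 7 (1R,2S,5S)-2-[(tert-butyldimethylsilyl)oxy]-2-methyl-5-(prop-1-en-2-yl)cyclopentane-1-carbaldehyde; 8 Meldrum's acid (2,2-dimethyl-1,3-dioxane-4,6-dione)
Product: 10 5-{[(1R,2S,5S)-2-[(tert-butyldimethylsilyl)oxy]-2-methyl-5-(prop-1-en-2-yl)cyclopentyl]methyl}-2,2-dimethyl-1,3-dioxane-4,6-dione, via alkylidene Meldrum's acid 9 (not isolated)
Conditions: Hantzsch ester, L-proline (20 mol %), EtOH, rt
Reagents that add atoms: none
Why: Organocatalytic reductive alkylation (Knoevenagel condensation, then conjugate reduction by the Hantzsch ester) should give the monoalkyl Meldrum's acid under near-neutral conditions; the α-stereocentre is already in its more stable arrangement (trans to isopropenyl).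

Step 6
Reactants: 10 5-{[(1R,2S,5S)-2-[(tert-butyldimethylsilyl)oxy]-2-methyl-5-(prop-1-en-2-yl)cyclopentyl]methyl}-2,2-dimethyl-1,3-dioxane-4,6-dione
Product: 11 lactone acid: trans-hydrindane (H-3a/H-7a anti) with OTBS (cis to C7) and CH3 on C1, equatorial CH3 on C4, equatorial CO2H on C6, and the axial C6 carbonyl closed as γ-lactone onto the axial C4 oxygen
Conditions: Mn(OAc)3·2H2O (2.2 equiv), AcOH, 40 °C
Reagents that add atoms: none
Why: Mn(OAc)3-mediated oxidative radical cyclisation with lactone annulation: the Meldrum's acid radical should add 6-endo to the CH2 terminus of the isopropenyl group (5-exo would need a trans-fused bicyclo[3.3.0]octane), the tertiary radical is oxidised to the cation and trapped by the axial carbonyl oxygen with loss of acetone; in the locked trans-hydrindane chair only the axial carbonyl on C6 reaches the axial lobe at C4, which sets C4 (O axial, CH3 equatorial) and marks the axial carbonyl of the prochiral C6 as the lactone.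

Step 7
Reactants: 11 lactone acid; 12 5-methylhexane-2,4-dione
Product: 14 3-acyl-5-methylhexane-2,4-dione whose acyl group is the C6 carbonyl of the lactone (triacylmethane; lactone intact), via acid chloride 13 (not isolated)
Conditions: (COCl)2, DMF (cat.), CH2Cl2, 0 °C → rt; then 12, MgCl2, pyridine, CH2Cl2, 0 °C → rt
Reagents that add atoms: none
Why: Acid chloride formation followed by magnesium-chelate C-acylation of a β-diketone at its central carbon should join the equatorial C6 carboxyl to the carbon that carries the isobutyryl group, leaving the lactone carbonyl untouched.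

Step 8
Reactants: 14 triacylmethane
Product: 15 spiro trione: 2'-(2-methylpropanoyl)cyclohexane-1',3',5'-trione spiro-fused at C6' to hydrindane C6; C4' is CH2, the C5' carbonyl is cis to the free axial C4-OH, C1 carries OTBS
Conditions: LiN(iPr)2 (3.3 equiv), THF, −78 → 0 °C; aq. HCl
Reagents that add atoms: none
Why: Intramolecular Claisen (Dieckmann-type) condensation: the dianion formed at the acetyl CH3 should attack the lactone carbonyl through a six-membered transition state, the tertiary C4 alkoxide leaves and the acidic triketone is deprotonated, which makes the closure irreversible; the lactone carbonyl thus becomes C5', next to the free CH2, and the spiro configuration is that fixed by the lactone.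

Step 9
Reactants: 15 spiro trione; 16 prenyl bromide (1-bromo-3-methylbut-2-ene)
Product: 18 silyl ether of the target (4',4'-diprenyl trione; OTBS on C1), via monoprenyl trione 17 (not isolated)
Conditions: NaOMe, MeOH, 0 °C → rt (prenyl bromide 2.5 equiv in all)
Reagents that add atoms: prenyl bromide (second equivalent of 16), CC(C)=CCBr
Why: Twofold C-alkylation of the β-triketone at its only enolisable ring CH2 (as in classical gem-diprenylations of acylphloroglucinol-derived triones): C6' is quaternary and C2' carries the acyl group, so the first equivalent of prenyl bromide gives 17 and the second must enter at the same carbon C4'; no stereocentre remains there.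

Step 10
Reactants: 18 silyl ether of the target
Product: 19 target CNP0273836.6
Conditions: HF·pyridine, pyridine, THF, 0 °C → rt
Reagents that add atoms: none
Why: Fluoride cleavage of the tertiary silyl ether under buffered conditions should leave the prenyl groups, both tertiary alcohols and the enolised triketone intact.

**Compound list**
1 | (1S,4S,6R)-1-methyl-4-(prop-1-en-2-yl)-7-oxabicyclo[4.1.0]heptane (cis-(S)-limonene 1,2-oxide) | C[C@]12CC[C@H](C(C)=C)C[C@H]1O2 | starting material
2 | (1S,2S,4S)-1-methyl-2-(phenylselanyl)-4-(prop-1-en-2-yl)cyclohexan-1-ol | C[C@]1(O)CC[C@H](C(C)=C)C[C@@H]1[Se]c1ccccc1 | intermediate (not isolated)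
3 | selenoxide of 2 | C[C@]1(O)CC[C@H](C(C)=C)C[C@@H]1[Se](=O)c1ccccc1 | intermediate (not isolated)
4 | (1S,4S)-1-methyl-4-(prop-1-en-2-yl)cyclohex-2-en-1-ol | O[C@]1(C)C=C[C@@H](C(C)=C)CC1 | intermediate
5 | (1R,2S,5R,6R)-2-methyl-5-(prop-1-en-2-yl)-7-oxabicyclo[4.1.0]heptan-2-ol | O[C@]1(C)[C@@H]2O[C@@H]2[C@@H](C(C)=C)CC1 | intermediate
6 | tert-butyldimethylsilyl ether of 5 | CC(C)(C)[Si](C)(C)O[C@]1(C)[C@@H]2O[C@@H]2[C@@H](C(C)=C)CC1 | intermediate
7 | (1R,2S,5S)-2-[(tert-butyldimethylsilyl)oxy]-2-methyl-5-(prop-1-en-2-yl)cyclopentane-1-carbaldehyde | O=C[C@@H]1[C@H](CC[C@]1(C)O[Si](C)(C)C(C)(C)C)C(C)=C | intermediate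
8 | Meldrum's acid | CC1(C)OC(=O)CC(=O)O1 | starting material
9 | alkylidene Meldrum's acid from 7 and 8 | CC1(C)OC(=O)C(=C[C@@H]2[C@H](CC[C@]2(C)O[Si](C)(C)C(C)(C)C)C(C)=C)C(=O)O1 | intermediate (not isolated)
10 | 5-{[(1R,2S,5S)-2-[(tert-butyldimethylsilyl)oxy]-2-methyl-5-(prop-1-en-2-yl)cyclopentyl]methyl}-2,2-dimethyl-1,3-dioxane-4,6-dione | CC1(C)OC(=O)C(C[C@@H]2[C@H](CC[C@]2(C)O[Si](C)(C)C(C)(C)C)C(C)=C)C(=O)O1 | intermediate
11 | lactone acid (trans-hydrindane; C6 CO2H equatorial; axial C6 carbonyl lactonised onto axial C4–O; C1 OTBS) | OC(=O)[C@@]12C[C@@H]3[C@H](CC[C@]3(C)O[Si](C)(C)C(C)(C)C)[C@@](C)(C1)OC2=O | intermediate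
12 | 5-methylhexane-2,4-dione | CC(=O)CC(=O)C(C)C | starting material
13 | acid chloride of 11 | ClC(=O)[C@@]12C[C@@H]3[C@H](CC[C@]3(C)O[Si](C)(C)C(C)(C)C)[C@@](C)(C1)OC2=O | intermediate (not isolated)
14 | triacylmethane (3-acyl-5-methylhexane-2,4-dione, acyl = C6 carbonyl of the lactone) | CC(=O)C(C(=O)C(C)C)C(=O)[C@@]12C[C@@H]3[C@H](CC[C@]3(C)O[Si](C)(C)C(C)(C)C)[C@@](C)(C1)OC2=O | intermediate
15 | spiro trione (C4' = CH2; C4–OH free; C1 OTBS) | C1C(=O)[C@@]2(C[C@@H]3[C@H](CC[C@]3(C)O[Si](C)(C)C(C)(C)C)[C@](C)(O)C2)C(=O)C(C(=O)C(C)C)=C1O | intermediate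
16 | prenyl bromide | CC(C)=CCBr | starting material
17 | monoprenyl trione | CC(C)=CCC1C(=O)[C@@]2(C[C@@H]3[C@H](CC[C@]3(C)O[Si](C)(C)C(C)(C)C)[C@](C)(O)C2)C(=O)C(C(=O)C(C)C)=C1O | intermediate (not isolated)
18 | silyl ether of the target | CC(C)=CCC1(CC=C(C)C)C(=O)[C@@]2(C[C@@H]3[C@H](CC[C@]3(C)O[Si](C)(C)C(C)(C)C)[C@](C)(O)C2)C(=O)C(C(=O)C(C)C)=C1O | intermediate
19 | target CNP0273836.6 | CC(C)=CCC1(CC=C(C)C)C(=O)[C@@]2(C[C@@H]3[C@H](CC[C@]3(C)O)[C@](C)(O)C2)C(=O)C(C(=O)C(C)C)=C1O | target

**Count:** 10 steps in total; longest linear sequence 10 steps.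

**Steps most likely to fail**

Step 4. The epoxide may ionise at the carbon next to the silyloxy carbon with methyl migration from the carbinol carbon (giving a hydroxy cyclohexanone), or a hydride may shift instead of the ring carbon. The fallback builds the same cyclopentane by ring cleavage and re-closure. It sets out from 1: periodic acid (H5IO6, THF–H2O) should cleave the epoxide to (S)-6-oxo-3-(prop-1-en-2-yl)heptanal F1. Piperidinium acetate should then effect the aldol condensation to (5R)-2-methyl-5-(prop-1-en-2-yl)cyclopent-1-ene-1-carbaldehyde F2. Alkaline H2O2 should epoxidise the enal anti to the isopropenyl group to (1R,2R,5S)-5-methyl-2-(prop-1-en-2-yl)-6-oxabicyclo[3.1.0]hexane-1-carbaldehyde F3. SmI2 (THF–MeOH, −90 °C) should open the epoxide reductively at the α-carbon to (1R,2S,5S)-2-hydroxy-2-methyl-5-(prop-1-en-2-yl)cyclopentane-1-carbaldehyde F4, the α-centre settling trans to isopropenyl. Silylation as in step 3 returns to the route at 7.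

Step 6. Oxidation of the tertiary radical may end in proton loss or acetate capture instead of lactone closure, or the 6-endo addition may be too slow and the radical is over-oxidised. The fallback forms the ring by polar alkylation and sets out from 7. Ene-type allylic chlorination (Ca(OCl)2, CO2, CH2Cl2–H2O, 0 °C) should give (1R,2S,5S)-2-[(tert-butyldimethylsilyl)oxy]-5-(3-chloroprop-1-en-2-yl)-2-methylcyclopentane-1-carbaldehyde F5. Reductive alkylation with 8 as in step 5 should give the chloroallyl Meldrum's acid F6. K2CO3 in DMF should close the six-membered ring by intramolecular C-allylation to the spiro Meldrum's acid with exocyclic methylene on C4 F7. A catalytic sulfonic acid in moist CH2Cl2 should then protonate the methylene group; the axial carbonyl traps the C4 cation and the dioxanedione ring is hydrolysed with loss of acetone, by the same geometric argument as in step 6, and the route is rejoined at 11.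

Step 8. The dianion may form at the isobutyryl methine instead of the acetyl CH3, or the triacylmethane may lose an acyl group by retro-Claisen cleavage before it cyclises. The fallback reverses the order of the two C–C bond formations and sets out from 11. Its carboxylate is left as the lithium salt and the lactone is opened by the terminal carbon of the dianion of 12 (LiN(iPr)2, THF, −78 → 0 °C) to the triketo acid F8 (C6 carries CO2H and the 3,5-dioxo-6-methylheptanoyl chain; C4–OH free). Activation of the acid (DCC, DMAP, CH2Cl2) should then C-acylate the diketone carbon next to the isobutyryl group and close the trione ring, returning to the route at 15.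

Further compounds
F1 | step 4 | (S)-6-oxo-3-(prop-1-en-2-yl)heptanal | O=CC[C@H](CCC(C)=O)C(C)=C
F2 | step 4 | (5R)-2-methyl-5-(prop-1-en-2-yl)cyclopent-1-ene-1-carbaldehyde | O=CC1=C(C)CC[C@@H]1C(C)=C
F3 | step 4 | (1R,2R,5S)-5-methyl-2-(prop-1-en-2-yl)-6-oxabicyclo[3.1.0]hexane-1-carbaldehyde | O=C[C@]12O[C@@]1(C)CC[C@@H]2C(C)=C
F4 | step 4 | (1R,2S,5S)-2-hydroxy-2-methyl-5-(prop-1-en-2-yl)cyclopentane-1-carbaldehyde | O=C[C@@H]1[C@H](CC[C@]1(C)O)C(C)=C
F5 | step 6 | (1R,2S,5S)-2-[(tert-butyldimethylsilyl)oxy]-5-(3-chloroprop-1-en-2-yl)-2-methylcyclopentane-1-carbaldehyde | O=C[C@@H]1[C@H](CC[C@]1(C)O[Si](C)(C)C(C)(C)C)C(=C)CCl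
F6 | step 6 | chloroallyl Meldrum's acid (10 with CH2Cl in place of the isopropenyl methyl) | CC1(C)OC(=O)C(C[C@@H]2[C@H](CC[C@]2(C)O[Si](C)(C)C(C)(C)C)C(=C)CCl)C(=O)O1
F7 | step 6 | spiro Meldrum's acid with exocyclic methylene on C4 | CC1(C)OC(=O)C2(C[C@@H]3[C@H](CC[C@]3(C)O[Si](C)(C)C(C)(C)C)C(=C)C2)C(=O)O1
F8 | step 8 | triketo acid (C6: CO2H and 3,5-dioxo-6-methylheptanoyl; C4–OH free; C1 OTBS) | OC(=O)[C@]1(C[C@@H]2[C@H](CC[C@]2(C)O[Si](C)(C)C(C)(C)C)[C@](C)(O)C1)C(=O)CC(=O)CC(=O)C(C)C
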